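**Plan**

1. Germacrane numbering is used: C1=C10 (C14 methyl on C10), C2 (OAc), C3, C4 (OH, C15 methyl), C5, C6 (O-methacryloyl), C7=C11, C8 and C12 in the lactone ring, C8=C9 exocyclic, C13 = CH2OH.
2. Retrosynthesis: after the C13 silyl ether, the C8=C9 enol-lactone bond and the C12 carbonyl are taken back to a 2,3,4-trisubstituted furan (ring O, C12–H, C11, C7, C8) as a masked butenolide, and the C2 carbinol to a C2 ketone. The ten-membered carbocycle is then cut at C3–C4, an aldol retron (C2=O, C4–OH), which opens it to a chloromethyl (Z)-enone / methyl ketone.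
3. The open chain is cut at C1–C2 (alkenyllithium acylation), C8–C9 (furyllithium alkylation) and C5–C6 (allylation), back to 3,4-bis(hydroxymethyl)furan, propargyl alcohol and a chloroacetyl Weinreb amide.
4. Forward: the furan is present from the start and receives the C4–C5 arm and the C9–C1 chain. The ten-membered ring is closed by C3–C4 bond formation (the only carbocycle-forming step). The furan is oxidised to the hydroxybutenolide and dehydrated to the ylidene butenolide at the end.
5. What makes the closure possible: the 1,3-oxygen pattern at C2/C4, and five sp2 ring atoms (furan edge C7=C8, Z-alkene C10=C1, carbonyl C2) that hold the C3 enolate and the C4 ketone on one side, so that only C3–C6 and C9 have to fold.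
6. Stereochemistry: C6 by reagent-controlled allylboration; C4 in the ring closure under control of C6; C2 by C4-hydroxyl-directed anti reduction; Z-C1=C10 from anti-carbomagnesiation of propargyl alcohol; C8=C9 geometry enforced by the ring.

Key step: step 10

**Route**

Step 1
Reactants: 1 propargyl alcohol
Product: 3 (Z)-3-iodo-2-methylprop-2-en-1-ol, via dimagnesium alkenoxide 2 (not isolated)
Conditions: MeMgBr (2.5 equiv), CuI (10 mol%), THF/Et2O, −10 °C to rt; then I2, −78 to 0 °C; aq NH4Cl
Reagents that add atoms: methylmagnesium bromide C[Mg]Br; iodine II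
Why: Copper-catalysed anti-carbomagnesiation of the propargylic magnesium alkoxide places Mg cis to the CH2O group (five-membered chelate 2), and iodinolysis with retention should give the Z iodide that later becomes the ring-cis C1=C10 alkene.

Step 2
Reactants: 3 (Z)-3-iodo-2-methylprop-2-en-1-ol
Product: 4 (Z)-3-bromo-1-iodo-2-methylprop-1-ene
Conditions: CBr4, PPh3, CH2Cl2, 0 °C
Reagents that add atoms: carbon tetrabromide BrC(Br)(Br)Br
Why: Appel bromination of the primary allylic alcohol is an SN2 process at carbon and should leave the alkenyl iodide and the alkene geometry untouched.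

Step 3
Reactants: 5 3,4-bis(hydroxymethyl)furan
Product: 6 [4-(TBDPS-oxymethyl)furan-3-yl]methanol (TBDPS = tert-butyldiphenylsilyl)
Conditions: NaH (1.0 equiv), THF, 0 °C; then TBDPSCl, 0 °C to rt
Reagents that add atoms: tert-butyl(chloro)diphenylsilane CC(C)(C)[Si](Cl)(c1ccccc1)c1ccccc1
Why: Monosilylation of a symmetric diol through its sparingly soluble monosodium alkoxide differentiates the future C6 and C13 arms.

Step 4
Reactants: 6 [4-(TBDPS-oxymethyl)furan-3-yl]methanol
Product: 7 4-(TBDPS-oxymethyl)furan-3-carbaldehyde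
Conditions: MnO2 (activated, excess), CH2Cl2, rt
Reagents that add atoms: none
Why: MnO2 oxidises the furylmethyl (benzylic-type) alcohol to the aldehyde without over-oxidation and without touching the silyl ether.

Step 5
Reactants: 7 4-(TBDPS-oxymethyl)furan-3-carbaldehyde
Product: 9 (R)-1-[4-(TBDPS-oxymethyl)furan-3-yl]but-3-en-1-ol, via borinate ester 8 (not isolated)
Conditions: lIpc2B(allyl) [B-allyldiisopinocampheylborane from (−)-α-pinene, made from (+)-Ipc2BOMe and allylMgBr], Et2O, −78 °C; then NaOH, H2O2, 0 °C to rt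
Reagents that add atoms: B-allyldiisopinocampheylborane from (−)-α-pinene C=CCB([C@H]1C[C@H]2C[C@@H]([C@@H]1C)C2(C)C)[C@H]1C[C@H]2C[C@@H]([C@@H]1C)C2(C)C
Why: Brown allylboration through the chair six-membered transition state; this reagent enantiomer should add allyl to the Re face of the aryl-type aldehyde and so set C6 as R.

Step 6
Reactants: 9 (R)-1-[4-(TBDPS-oxymethyl)furan-3-yl]but-3-en-1-ol; 4 (Z)-3-bromo-1-iodo-2-methylprop-1-ene
Product: 11 (R)-1-{4-(TBDPS-oxymethyl)-2-[(Z)-3-iodo-2-methylprop-2-en-1-yl]furan-3-yl}but-3-en-1-ol, via dilithio species 10 (not isolated)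
Conditions: nBuLi (2.2 equiv), THF, −78 to 0 °C; then 4, −78 °C to rt; aq NH4Cl
Reagents that add atoms: none
Why: Alkoxide-directed lithiation of a 3-furylcarbinol at the adjacent α-position (C8) followed by SN2 alkylation of the furyllithium with the primary allylic bromide forms C8–C9; iodine–lithium exchange with the weakly basic furyllithium is unfavourable, so the Z iodoalkene should survive.

Step 7
Reactants: 11 (R)-1-{4-(TBDPS-oxymethyl)-2-[(Z)-3-iodo-2-methylprop-2-en-1-yl]furan-3-yl}but-3-en-1-ol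
Product: 12 triethylsilyl (TES) ether of 11
Conditions: TESCl, imidazole, DMF, 0 °C to rt
Reagents that add atoms: chlorotriethylsilane CC[Si](Cl)(CC)CC
Why: Standard silylation of the secondary alcohol; TES is chosen as a bulky, non-chelating group that can later be removed in the presence of the primary TBDPS ether.

Step 8
Reactants: 12 TES ether of 11; 13 2-chloro-N-methoxy-N-methylacetamide
Product: 16 (Z)-1-chloro-4-methyl-5-{3-[(R)-1-(TES-oxy)but-3-en-1-yl]-4-(TBDPS-oxymethyl)furan-2-yl}pent-3-en-2-one, via alkenyllithium 14 (not isolated), via lithium hemiaminal alkoxide 15 (not isolated)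
Conditions: tBuLi (2.1 equiv), Et2O, −78 °C; then 13, −78 °C; aq NH4Cl
Reagents that add atoms: none
Why: Iodine–lithium exchange proceeds with retention of alkene geometry, and the Weinreb ketone synthesis stops at the chelated adduct 15, so the Z chloromethyl enone (C2, C3) should form without over-addition.

Step 9
Reactants: 16 (Z)-chloromethyl enone with terminal alkene
Product: 17 (Z)-1-chloro-4-methyl-5-{3-[(R)-3-oxo-1-(TES-oxy)butyl]-4-(TBDPS-oxymethyl)furan-2-yl}pent-3-en-2-one
Conditions: PdCl2 (10 mol%), Cu(OAc)2 (20 mol%), O2 (1 atm), DMA/H2O 7:1, rt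
Reagents that add atoms: water O
Why: Tsuji–Wacker oxidation by Markovnikov hydroxypalladation of the only monosubstituted alkene gives the C4 methyl ketone; the trisubstituted enone alkene is inert and the acetate-buffered co-oxidant keeps the medium mild for the TES ether and the chloroketone.

Step 10
Reactants: 17 open-chain chloromethyl (Z)-enone / methyl ketone
Product: 20 (1(10)Z,4R,6R)-4-hydroxy-6-(TES-oxy)-13-(TBDPS-oxy)-8,12-epoxygermacra-1(10),7,11-trien-2-one, via samarium dienolate 18 (not isolated), via samarium aldolate 19 (not isolated)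
Conditions: SmI2 (2.5 equiv), THF, −78 °C, slow addition of 17 (final about 0.003 M); sat. aq NH4Cl at −78 °C
Reagents that add atoms: none
Why: Two single-electron transfers from SmI2 cleave the C3–Cl bond and give the trivalent-samarium dienolate 18 regiospecifically at C3, which adds to the C4 ketone through a samarium-bridged six-membered chair-like array (O2–Sm–O4) to give aldolate 19. The closest known reaction type is the SmI2-promoted intramolecular Reformatsky-type aldol cyclisation of α-halo ketones and esters onto carbonyl groups, which is established for medium rings. The ten-membered carbocycle is closed in the 10-(enolendo)-exo-trig mode, helped by the five sp2 ring atoms (furan edge C7=C8, Z-alkene C10=C1, C2) that hold both reacting ends on one side. The new stereocentre C4 is controlled by C6: allylic strain against the C8 side chain places C6–H in the furan plane and the bulky, non-chelating TES-oxy group on the furan face away from the closing chain, so the ketone should be attacked with its samarium-bound oxygen turned away from that group, giving C4–O trans to C6–O. The step needs regioselective enolate formation (secured by the C–Cl bond, so neither ketone is enolised and the β-silyloxy group at C6 is not eliminated), chemoselective reduction (the α-chloro ketone is reduced far faster than the dialkyl ketone or the enone at −78 °C) and ring closure over oligomerisation (high dilution, slow addition). The Z geometry of C1=C10 should be retained because the enolate is only cross-conjugated to it.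

Step 11
Reactants: 20 ten-membered β-hydroxy enone
Product: 22 (1(10)Z,2S,4S,6R)-6-(TES-oxy)-13-(TBDPS-oxy)-8,12-epoxygermacra-1(10),7,11-triene-2,4-diol, via alkoxyborohydride 21 (not isolated)
Conditions: Me4NBH(OAc)3 (5 equiv), MeCN/AcOH 1:1, −30 °C; aq potassium sodium tartrate
Reagents that add atoms: none
Why: Evans–Saksena reduction: the C4 hydroxyl exchanges onto boron (21) and hydride is delivered intramolecularly to the C2 ketone (1,2-reduction of the enone), which should give the 2,4-anti diol and set C2.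

Step 12
Reactants: 22 2,4-diol
Product: 23 2-acetate of 22
Conditions: Ac2O, pyridine, DMAP (cat.), CH2Cl2, 0 °C
Reagents that add atoms: acetic anhydride CC(=O)OC(C)=O
Why: Acylation of the secondary allylic C2 hydroxyl is much faster than that of the tertiary C4 hydroxyl, which should stay free.

Step 13
Reactants: 23 2-acetate with C6–OTES
Product: 24 (1(10)Z,2S,4R,6R)-2-acetoxy-13-(TBDPS-oxy)-8,12-epoxygermacra-1(10),7,11-triene-4,6-diol
Conditions: HF·pyridine, pyridine, THF, 0 °C
Reagents that add atoms: none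
Why: Buffered HF cleaves the secondary TES ether much faster than the primary TBDPS ether and leaves the acetate untouched.

Step 14
Reactants: 24 4,6-diol 2-acetate
Product: 25 6-methacrylate of 24 ((2S,4S,6R), furan intact)
Conditions: methacrylic anhydride, Et3N, DMAP (cat.), CH2Cl2, 0 °C to rt
Reagents that add atoms: methacrylic anhydride C=C(C)C(=O)OC(=O)C(C)=C
Why: DMAP-catalysed (Steglich-type) acylation of the only secondary hydroxyl; the tertiary C4 hydroxyl should not react with a limited amount of anhydride.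

Step 15
Reactants: 25 furan with both esters in place
Product: 27 (1(10)Z,2S,4S,6R)-2-acetoxy-4,8-dihydroxy-6-(methacryloyloxy)-13-(TBDPS-oxy)germacra-1(10),7(11)-dien-12,8-olide (C8 epimers), via endoperoxide 26 (not isolated)
Conditions: O2, tetraphenylporphyrin (cat.), iPr2NEt, CH2Cl2, visible light, −78 °C
Reagents that add atoms: oxygen O=O
Why: Singlet oxygen adds [4+2] across C8/C12 of the electron-rich furan far faster than it reacts with the deactivated C1=C10 alkene, and base-induced Kornblum–DeLaMare fragmentation of 26 by removal of the only available hydrogen (C12–H) fixes the carbonyl at C12 and the hydroxyl at C8.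

Step 16
Reactants: 27 8-hydroxybutenolide
Product: 29 (1(10)Z,2S,4S,6R,8E)-2-acetoxy-4-hydroxy-6-(methacryloyloxy)-13-(TBDPS-oxy)germacra-1(10),7(11),8-trien-12,8-olide, via lactol mesylate 28 (not isolated)
Conditions: MsCl (1.3 equiv), Et3N, CH2Cl2, −20 to 0 °C
Reagents that add atoms: none
Why: Sulfonylation of the acidic lactol hydroxyl and E1-type loss of mesylate, with deprotonation at the allylic C9 (the only carbon next to C8 that carries hydrogen), should give the conjugated enol lactone; the ring allows only the geometry with C10 cis to C7.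

Step 17
Reactants: 29 TBDPS ether of the target
Product: 30 (1(10)Z,2S,4S,6R,8E)-2-acetoxy-4,13-dihydroxy-6-(methacryloyloxy)germacra-1(10),7(11),8-trien-12,8-olide (CNP0246543.1)
Conditions: HF·pyridine, pyridine, THF, 0 °C to rt
Reagents that add atoms: none
Why: Buffered fluoride cleaves the primary silyl ether under conditions that should leave both esters, the tertiary alcohol and the enol lactone intact.

**Compound list**

1 | propargyl alcohol | C#CCO | starting material
2 | bromomagnesium (Z)-3-(bromomagnesio)-2-methylprop-2-en-1-olate | Br[Mg]OC/C(C)=C\[Mg]Br | intermediate (not isolated)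
3 | (Z)-3-iodo-2-methylprop-2-en-1-ol | OC/C(C)=C\I | intermediate
4 | (Z)-3-bromo-1-iodo-2-methylprop-1-ene | BrC/C(C)=C\I | intermediate
5 | 3,4-bis(hydroxymethyl)furan | OCc1cocc1CO | starting material
6 | [4-(TBDPS-oxymethyl)furan-3-yl]methanol | OCc1cocc1CO[Si](c2ccccc2)(c2ccccc2)C(C)(C)C | intermediate
7 | 4-(TBDPS-oxymethyl)furan-3-carbaldehyde | O=Cc1cocc1CO[Si](c2ccccc2)(c2ccccc2)C(C)(C)C | intermediate
8 | diisopinocampheylborinate ester of 9 | C=CC[C@@H](OB([C@H]1C[C@H]2C[C@@H]([C@@H]1C)C2(C)C)[C@H]3C[C@H]4C[C@@H]([C@@H]3C)C4(C)C)c5cocc5CO[Si](c6ccccc6)(c6ccccc6)C(C)(C)C | intermediate (not isolated)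
9 | (R)-1-[4-(TBDPS-oxymethyl)furan-3-yl]but-3-en-1-ol | C=CC[C@@H](O)c1cocc1CO[Si](c2ccccc2)(c2ccccc2)C(C)(C)C | intermediate
10 | C8-lithiated lithium alkoxide of 9 | C=CC[C@@H](O[Li])c1c([Li])occ1CO[Si](c2ccccc2)(c2ccccc2)C(C)(C)C | intermediate (not isolated)
11 | (R)-1-{4-(TBDPS-oxymethyl)-2-[(Z)-3-iodo-2-methylprop-2-en-1-yl]furan-3-yl}but-3-en-1-ol | C=CC[C@@H](O)c1c(C/C(C)=C\I)occ1CO[Si](c2ccccc2)(c2ccccc2)C(C)(C)C | intermediate
12 | TES ether of 11 (6R) | C=CC[C@@H](O[Si](CC)(CC)CC)c1c(C/C(C)=C\I)occ1CO[Si](c2ccccc2)(c2ccccc2)C(C)(C)C | intermediate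
13 | 2-chloro-N-methoxy-N-methylacetamide | CON(C)C(=O)CCl | starting material
14 | (Z)-alkenyllithium from 12 | C=CC[C@@H](O[Si](CC)(CC)CC)c1c(C/C(C)=C\[Li])occ1CO[Si](c2ccccc2)(c2ccccc2)C(C)(C)C | intermediate (not isolated)
15 | lithium hemiaminal alkoxide (adduct of 14 and 13) | C=CC[C@@H](O[Si](CC)(CC)CC)c1c(C/C(C)=C\C(O[Li])(CCl)N(C)OC)occ1CO[Si](c2ccccc2)(c2ccccc2)C(C)(C)C | intermediate (not isolated)
16 | (Z)-1-chloro-4-methyl-5-{3-[(R)-1-(TES-oxy)but-3-en-1-yl]-4-(TBDPS-oxymethyl)furan-2-yl}pent-3-en-2-one | C=CC[C@@H](O[Si](CC)(CC)CC)c1c(C/C(C)=C\C(=O)CCl)occ1CO[Si](c2ccccc2)(c2ccccc2)C(C)(C)C | intermediate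
17 | (Z)-1-chloro-4-methyl-5-{3-[(R)-3-oxo-1-(TES-oxy)butyl]-4-(TBDPS-oxymethyl)furan-2-yl}pent-3-en-2-one | CC(=O)C[C@@H](O[Si](CC)(CC)CC)c1c(C/C(C)=C\C(=O)CCl)occ1CO[Si](c2ccccc2)(c2ccccc2)C(C)(C)C | intermediate
18 | diiodosamarium dienolate of 17 (C3=C2–O–Sm) | CC(=O)C[C@@H](O[Si](CC)(CC)CC)c1c(C/C(C)=C\C(=C)O[Sm](I)I)occ1CO[Si](c2ccccc2)(c2ccccc2)C(C)(C)C | intermediate (not isolated)
19 | diiodosamarium C4-alkoxide (aldolate) of 20 | CC[Si](CC)(CC)O[C@@H]1C[C@@](C)(O[Sm](I)I)CC(=O)/C=C(C)\Cc2occ(CO[Si](c3ccccc3)(c3ccccc3)C(C)(C)C)c21 | intermediate (not isolated)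
20 | (1(10)Z,4R,6R)-4-hydroxy-6-(TES-oxy)-13-(TBDPS-oxy)-8,12-epoxygermacra-1(10),7,11-trien-2-one | CC[Si](CC)(CC)O[C@@H]1C[C@@](C)(O)CC(=O)/C=C(C)\Cc2occ(CO[Si](c3ccccc3)(c3ccccc3)C(C)(C)C)c21 | intermediate
21 | tetramethylammonium C4-alkoxy(diacetoxy)hydroborate of 20 | C[N+](C)(C)C.CC[Si](CC)(CC)O[C@@H]1C[C@@](C)(O[BH-](OC(C)=O)OC(C)=O)CC(=O)/C=C(C)\Cc2occ(CO[Si](c3ccccc3)(c3ccccc3)C(C)(C)C)c21 | intermediate (not isolated)
22 | (1(10)Z,2S,4S,6R)-6-(TES-oxy)-13-(TBDPS-oxy)-8,12-epoxygermacra-1(10),7,11-triene-2,4-diol | CC[Si](CC)(CC)O[C@@H]1C[C@@](C)(O)C[C@H](O)/C=C(C)\Cc2occ(CO[Si](c3ccccc3)(c3ccccc3)C(C)(C)C)c21 | intermediate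
23 | 2-acetate of 22 (2S,4S,6R) | CC[Si](CC)(CC)O[C@@H]1C[C@@](C)(O)C[C@H](OC(C)=O)/C=C(C)\Cc2occ(CO[Si](c3ccccc3)(c3ccccc3)C(C)(C)C)c21 | intermediate
24 | (1(10)Z,2S,4R,6R)-2-acetoxy-13-(TBDPS-oxy)-8,12-epoxygermacra-1(10),7,11-triene-4,6-diol | O[C@@H]1C[C@@](C)(O)C[C@H](OC(C)=O)/C=C(C)\Cc2occ(CO[Si](c3ccccc3)(c3ccccc3)C(C)(C)C)c21 | intermediate
25 | 6-methacrylate of 24 (2S,4S,6R) | C=C(C)C(=O)O[C@@H]1C[C@@](C)(O)C[C@H](OC(C)=O)/C=C(C)\Cc2occ(CO[Si](c3ccccc3)(c3ccccc3)C(C)(C)C)c21 | intermediate
26 | C8/C12 endoperoxide of 25 | C=C(C)C(=O)O[C@@H]1C[C@@](C)(O)C[C@H](OC(C)=O)/C=C(C)\CC23OOC(O2)C(CO[Si](c4ccccc4)(c4ccccc4)C(C)(C)C)=C31 | intermediate (not isolated)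
27 | (1(10)Z,2S,4S,6R)-2-acetoxy-4,8-dihydroxy-6-(methacryloyloxy)-13-(TBDPS-oxy)germacra-1(10),7(11)-dien-12,8-olide (C8 epimers) | C=C(C)C(=O)O[C@@H]1C[C@@](C)(O)C[C@H](OC(C)=O)/C=C(C)\CC2(O)OC(=O)C(CO[Si](c3ccccc3)(c3ccccc3)C(C)(C)C)=C21 | intermediate
28 | C8 methanesulfonate of 27 | C=C(C)C(=O)O[C@@H]1C[C@@](C)(O)C[C@H](OC(C)=O)/C=C(C)\CC2(OS(C)(=O)=O)OC(=O)C(CO[Si](c3ccccc3)(c3ccccc3)C(C)(C)C)=C21 | intermediate (not isolated)
29 | (1(10)Z,2S,4S,6R,8E)-2-acetoxy-4-hydroxy-6-(methacryloyloxy)-13-(TBDPS-oxy)germacra-1(10),7(11),8-trien-12,8-olide | C=C(C)C(=O)O[C@@H]1C[C@@](C)(O)C[C@H](OC(C)=O)/C=C(C)\C=C2\OC(=O)C(CO[Si](c3ccccc3)(c3ccccc3)C(C)(C)C)=C21 | intermediate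
30 | (1(10)Z,2S,4S,6R,8E)-2-acetoxy-4,13-dihydroxy-6-(methacryloyloxy)germacra-1(10),7(11),8-trien-12,8-olide (CNP0246543.1) | C=C(C)C(=O)O[C@@H]1C[C@@](C)(O)C[C@H](OC(C)=O)/C=C(C)\C=C2\OC(=O)C(CO)=C21 | target

**Step count and risks**

Total: 17 steps. Longest linear sequence: 15 steps (steps 3 to 17, from 5); steps 1 and 2 supply bromide 4 for the convergent step 6.

Steps most likely to fail:

1. Step 10. The samarium enolate may be protonated or react intermolecularly instead of closing the strained ten-membered ring, the aldolate may revert by retro-aldol, and the ketone may be attacked on the wrong face so that C4 is formed with poor or reversed selectivity. Fallback (sets out from 11, comes back at 20): the C3–C4 bond is made in the open chain under chelation control and the ring is closed at C1–C2 instead. Alcohol 11 is converted (NaH, 4-methoxybenzyl chloride, DMF) into the p-methoxybenzyl ether F1. Tsuji–Wacker oxidation as in step 9 gives the methyl ketone F2. Hosomi–Sakurai allylation (allyltrimethylsilane, TiCl4, CH2Cl2, −78 °C) through the six-membered titanium chelate of the C4 ketone and the C6 ether oxygen should give the 4,6-anti tertiary homoallylic alcohol F3. Lemieux–Johnson cleavage of the monosubstituted alkene (OsO4 cat., NMO, then NaIO4) gives the β-hydroxy aldehyde F4, with C2 at the aldehyde level. Intramolecular Nozaki–Hiyama–Kishi coupling of the Z-alkenyl iodide with the aldehyde (CrCl2, NiCl2 cat., DMSO/THF, high dilution) closes the ten-membered ring as the macrocyclic C2 carbinol F5 (either C2 epimer serves). MnO2 oxidises the allylic alcohol to the macrocyclic enone F6. DDQ (CH2Cl2, pH 7 buffer) removes the p-methoxybenzyl group to give the dihydroxy enone F7. TESCl/imidazole silylates only the secondary C6 hydroxyl and returns 20.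

2. Step 16. The C8 cation may be captured across the ring by the free C4 hydroxyl (bridged ketal), or the tertiary alcohol may be sulfonylated and dehydrated, instead of clean loss of the C9 proton. Fallback (sets out from 25, comes back at 30): the C4 hydroxyl is masked before the furan is oxidised. Treatment of 25 with TMSOTf/2,6-lutidine gives the C4 trimethylsilyl ether F8. Photo-oxygenation as in step 15 gives the silylated hydroxybutenolide F9. With no free hydroxyl left, dehydration can be run under acid catalysis (camphorsulfonic acid cat., toluene, 4 Å molecular sieves) to give the bis-silylated ylidene butenolide F10. HF·pyridine then removes both silyl groups and gives 30 directly.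

3. Step 6. Metalation may occur at the other furan α-position (C12), and the furyllithium may undergo halogen–metal exchange or coupling with the allylic bromide instead of clean alkylation. Fallback (sets out from 7, comes back at 11): the order of allylation and alkylation is reversed and the directing group is changed. Aldehyde 7 is converted in situ into its α-amino alkoxide with LiN(Me)CH2CH2NMe2 (THF, −78 °C). nBuLi then metalates the only α-position ortho to this group (C8), and alkylation with 4 followed by aqueous work-up releases the 2-alkylated aldehyde F11. Allylboration exactly as in step 5 gives 11.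

**Further compounds**

F1 | step 10 | p-methoxybenzyl ether of 11 | C=CC[C@@H](OCc1ccc(OC)cc1)c2c(C/C(C)=C\I)occ2CO[Si](c3ccccc3)(c3ccccc3)C(C)(C)C
F2 | step 10 | methyl ketone from F1 (C4 ketone, alkenyl iodide retained) | CC(=O)C[C@@H](OCc1ccc(OC)cc1)c2c(C/C(C)=C\I)occ2CO[Si](c3ccccc3)(c3ccccc3)C(C)(C)C
F3 | step 10 | (4S,6R) tertiary homoallylic alcohol (4,6-anti) | C=CC[C@](C)(O)C[C@@H](OCc1ccc(OC)cc1)c2c(C/C(C)=C\I)occ2CO[Si](c3ccccc3)(c3ccccc3)C(C)(C)C
F4 | step 10 | β-hydroxy aldehyde (C2 aldehyde) | O=CC[C@](C)(O)C[C@@H](OCc1ccc(OC)cc1)c2c(C/C(C)=C\I)occ2CO[Si](c3ccccc3)(c3ccccc3)C(C)(C)C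
F5 | step 10 | macrocyclic C2 carbinol with C6 p-methoxybenzyl ether (C2 epimers) | COc1ccc(CO[C@@H]2C[C@@](C)(O)CC(O)/C=C(C)\Cc3occ(CO[Si](c4ccccc4)(c4ccccc4)C(C)(C)C)c32)cc1
F6 | step 10 | macrocyclic enone with C6 p-methoxybenzyl ether | COc1ccc(CO[C@@H]2C[C@@](C)(O)CC(=O)/C=C(C)\Cc3occ(CO[Si](c4ccccc4)(c4ccccc4)C(C)(C)C)c32)cc1
F7 | step 10 | 4,6-dihydroxy enone (de-silylated 20) | O[C@@H]1C[C@@](C)(O)CC(=O)/C=C(C)\Cc2occ(CO[Si](c3ccccc3)(c3ccccc3)C(C)(C)C)c21
F8 | step 16 | C4 trimethylsilyl ether of 25 | C=C(C)C(=O)O[C@@H]1C[C@@](C)(O[Si](C)(C)C)C[C@H](OC(C)=O)/C=C(C)\Cc2occ(CO[Si](c3ccccc3)(c3ccccc3)C(C)(C)C)c21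
F9 | step 16 | C4 trimethylsilyl ether of 27 | C=C(C)C(=O)O[C@@H]1C[C@@](C)(O[Si](C)(C)C)C[C@H](OC(C)=O)/C=C(C)\CC2(O)OC(=O)C(CO[Si](c3ccccc3)(c3ccccc3)C(C)(C)C)=C21
F10 | step 16 | C4 trimethylsilyl ether of 29 | C=C(C)C(=O)O[C@@H]1C[C@@](C)(O[Si](C)(C)C)C[C@H](OC(C)=O)/C=C(C)\C=C2\OC(=O)C(CO[Si](c3ccccc3)(c3ccccc3)C(C)(C)C)=C21
F11 | step 6 | 4-(TBDPS-oxymethyl)-2-[(Z)-3-iodo-2-methylprop-2-en-1-yl]furan-3-carbaldehyde | O=Cc1c(C/C(C)=C\I)occ1CO[Si](c2ccccc2)(c2ccccc2)C(C)(C)C
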